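## Analysis of the target

Target 22 is a C20 prostanoid methyl ester. Its only ring, C8–C9–C10–C11–C12, is a cyclopent-2-enone (C9=O, C10(Br)=C11) that ends in a tertiary carbinol at C12 and a methine at C8. C8 carries the C1–C7 chain with the contiguous triol C5/C6/C7, and C12 carries the (2Z,5Z)-octa-2,5-dienyl chain C13–C20. The five stereocentres are 5S, 6S, 7S, 8R and 12S. The triol has the 5,6-anti/6,7-syn pattern of C4, C3 and C2 of L-arabinose; the two chains are trans on the ring, so the C12 hydroxyl is cis to the C8 chain and 1,3-related to the C7 hydroxyl. C8 is α to the ketone and lies between two β-oxygens (O7, O12), so it can epimerize, and the molecule can lose water across C7–C8 or open by retro-aldol cleavage. The α-bromoenone is sensitive to nucleophiles and reductants, the skipped Z,Z-diene rules out bromine, hydrogenation and radical conditions late in the route, and the free 5-hydroxyl can lactonize onto the C1 ester. The hard parts are the fully substituted C12 next to C8 inside a ring that already bears the halogen, and the absolute relationship between this ring and the triol. The feature that invites the key move: the ring is a 4-hydroxy-4,5-disubstituted cyclopent-2-enone, so C9, C10, C11, C12 and the ketone oxygen can be read as a 3-bromofuran, C8 as a furyl carbinol carbon, and C8 to C4 as the carbon chain of a pentose.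

## Retrosynthetic reasoning

22 from 21: only the O5–Si bond is cut. The 5-hydroxyl is freed last and under buffered fluoride, because a free 5-hydroxyl next to the methyl ester lactonizes under acid or base.

21 from 20: no bond of the skeleton is cut; C8 is inverted. 20 is the C8 epimer, with the two carbon chains cis on the ring. 21, with the chains trans, should be the more stable isomer, so C8 is set by equilibration through the enol. This is accepted because the key step fixes the non-epimerizable C12 and can only deliver C8 trans to the C12 hydroxyl.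

20 from 19: the O6/O7 acetonide is removed while O5 stays silylated, so that no lactone can form and the C7 oxygen is a poor leaving group during the equilibration.

19 from 18 (key disconnection): the ring bond C8–C12 and the C12–OH bond are cut, and C9–C12 with the ring oxygen are folded back into a 3-bromofuran. Forward, the furylcarbinol 18 is ionized, the solvent delivers the hydroxyl to C12, and a 4π electrocyclization closes C8–C12. This one operation makes the five-membered ring, the quaternary carbinol C12 and the α-bromoenone from an aromatic precursor. It is stereoconvergent: both C8 epimers of 18 give the same cation. Cutting here, and not at C7–C8, lets C7 come from the chiral pool together with C5 and C6, and turns the C8 carbinol of 18 into a centre that need not be controlled.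

18 from 16 and 8: the C8–C9 bond (carbinol carbon to furan C2) is cut. The bromine of 16 directs lithiation to the adjacent α-position, so the union of the two fragments of similar size is one step, and its diastereoselectivity is irrelevant.

8 from 1: aldehyde 8 is L-arabinose (1) with sugar C1 as C8, sugar C2–C4 as C7–C5 and sugar C5 as C4. Only the C4–C3 bond is made, by radical addition of the C5 iodide 6 to a three-carbon acceptor. The trans-fused O6/O7 acetonide is kept on purpose, because in the key step it holds O5 away from the cationic C8.

16 from 14 and 11: the C14=C15 double bond is cut (Z-selective Wittig). 14 is the one-carbon homologue of commercial aldehyde 12, which already carries the bromine in the right place. 11 comes from leaf alcohol 9, which brings the C17=C18 Z-alkene.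

## Alternatives that were turned down

Alternative 1: the textbook disconnection at C7–C8. The α′-lithium enolate of the preformed cyclopentenone A1 (hydroxyl silylated) would be added to the chiral aldehyde A2 in an aldol reaction. Turned down because:
- A1 with its tertiary carbinol must first be made as a single enantiomer, a problem of its own that costs a resolution or an asymmetric step.
- C7 would be created next to an α,β-dioxygenated aldehyde, where Felkin and chelation control oppose each other.
- C8 would be controlled only by the steric difference between a silyloxy group and a CH2 group on C12, so up to four diastereomers must be expected.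
- The enolate sits next to a β-silyloxy leaving group.
- The step sets two centres and builds no ring.

Alternative 2: disconnection at C12–C13, the fully substituted carbon. An α-selective allylic barium reagent made from chloride A4 would add to the C12 ketone of the transposed cyclopentenone A3, anti to the C8 chain, followed by oxidation of the C9 carbinol. A3 would come from the same kind of furan rearrangement with the hydroxyl entering at an unsubstituted furan carbon. Turned down because:
- A3 is a β-bromoenone, a vinylogous acyl bromide. It would have to survive hot aqueous Lewis acid and then a basic organometallic that can also attack C10 by addition–elimination.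
- The C9 carbinol must be carried and oxidized, and A4 must be made (at least three extra steps).
- The risk would be spread over two demanding steps instead of one.

Alternative 3: disconnection at C8–C12 by an aldol reaction of the acyclic cis-enedione A5, which would come from oxidative opening of a 2,5-dialkylfuran lacking the C8 hydroxyl. The forward key step is a base-mediated intramolecular aldol cyclization. Turned down because:
- A5 has two enolizable methylene groups. C13, which is also allylic to C14=C15, is the more acidic, so ring closure would occur mainly between C13 and C9 and the diene would move into conjugation.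
- The C8 enolate has the C7 oxygen in the β-position and would eliminate.
- Nothing in A5 relates C8 and C12 to C7.
- C8 would first have to be deoxygenated.

Key step: step 13

Remark: prostanoid numbering of the target (C1 = ester carbon, ring = C8–C12, C13–C20 = octadienyl chain) is used for all intermediates; the sense of torquoselectivity in step 13 is an assumption, argued there from the structure.

## Steps

Step 1
Reactants: 1 L-arabinose
Product: 2 L-arabinose diethyl dithioacetal
Conditions: EtSH, conc. HCl, 0 °C
Reagents that add atoms: ethanethiol (CCS)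
Why: Fischer-type dithioacetalization opens the pyranose and masks sugar C1 (the future C8) while the three carbinol centres (future C7, C6, C5) are untouched.

Step 2
Reactants: 2 L-arabinose diethyl dithioacetal
Product: 3 2,3:4,5-di-O-isopropylidene-L-arabinose diethyl dithioacetal
Conditions: 2,2-dimethoxypropane, acetone, p-TsOH (cat.), rt
Reagents that add atoms: 2,2-dimethoxypropane (COC(C)(C)OC)
Why: Acetalization under thermodynamic control gives the trans-dioxolane on the threo O2/O3 pair and the terminal dioxolane on O4/O5, the usual pattern for arabinose dithioacetals.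

Step 3
Reactants: 3 2,3:4,5-di-O-isopropylidene-L-arabinose diethyl dithioacetal
Product: 4 2,3-O-isopropylidene-L-arabinose diethyl dithioacetal
Conditions: AcOH–H2O (7:3), 40 °C
Reagents that add atoms: none
Why: Selective acetal hydrolysis: the terminal dioxolane is cleaved faster than the internal trans-fused one, which frees only O4 and O5.

Step 4
Reactants: 4 2,3-O-isopropylidene-L-arabinose diethyl dithioacetal
Product: 5 5-deoxy-5-iodo-2,3-O-isopropylidene-L-arabinose diethyl dithioacetal
Conditions: I2, PPh3, imidazole, THF, 0 °C to rt
Reagents that add atoms: iodine (II)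
Why: Appel-type iodination is selective for the primary hydroxyl of the 1,2-diol; the secondary carbinol (future C5) keeps its configuration.

Step 5
Reactants: 5 5-deoxy-5-iodo-2,3-O-isopropylidene-L-arabinose diethyl dithioacetal
Product: 6 5-deoxy-5-iodo-2,3-O-isopropylidene-4-O-triisopropylsilyl-L-arabinose diethyl dithioacetal
Conditions: TIPSOTf, 2,6-lutidine, CH2Cl2, −40 to 0 °C
Reagents that add atoms: triisopropylsilyl triflate (CC(C)[Si](OS(=O)(=O)C(F)(F)F)(C(C)C)C(C)C)
Why: Silylation of the hindered secondary alcohol with a silyl triflate; the acid-stable silyl ether blocks lactone formation until the last step.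

Step 6
Reactants: 6 5-deoxy-5-iodo-2,3-O-isopropylidene-4-O-triisopropylsilyl-L-arabinose diethyl dithioacetal
Product: 7 methyl 5,6,7-trideoxy-2,3-O-isopropylidene-4-O-triisopropylsilyl-L-arabino-octuronate diethyl dithioacetal
Conditions: methyl acrylate (10 equiv), Bu3SnH (slow addition), AIBN (cat.), benzene, 80 °C
Reagents that add atoms: methyl acrylate (C=CC(=O)OC)
Why: Giese reaction: the primary radical from the C–I bond adds to the acrylate and the adduct radical is reduced by the tin hydride, which appends C3, C2 and C1 to C4 in one step without touching a stereocentre.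

Step 7
Reactants: 7 methyl 5,6,7-trideoxy-2,3-O-isopropylidene-4-O-triisopropylsilyl-L-arabino-octuronate diethyl dithioacetal
Product: 8 methyl 5,6,7-trideoxy-2,3-O-isopropylidene-4-O-triisopropylsilyl-aldehydo-L-arabino-octuronate
Conditions: I2, NaHCO3, acetone–H2O (9:1), 0 °C
Reagents that add atoms: water (O)
Why: Oxidative hydrolysis of the dithioacetal under buffered conditions frees the C8 aldehyde; acetonide, silyl ether and ester survive, and the α-alkoxy aldehyde is used at once.

Step 8
Reactants: 9 (Z)-hex-3-en-1-ol
Product: 10 (Z)-1-iodohex-3-ene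
Conditions: I2, PPh3, imidazole, CH2Cl2, 0 °C
Reagents that add atoms: iodine (II)
Why: Appel-type iodination of the primary alcohol; the Z-alkene (future C17=C18) is not touched.

Step 9
Reactants: 10 (Z)-1-iodohex-3-ene
Product: 11 [(3Z)-hex-3-en-1-yl]triphenylphosphonium iodide
Conditions: PPh3, MeCN, reflux
Reagents that add atoms: triphenylphosphine (c1ccc(cc1)P(c1ccccc1)c1ccccc1)
Why: SN2 quaternization of the phosphine by the primary iodide.

Step 10
Reactants: 12 4-bromofuran-2-carbaldehyde
Product: 14 2-(4-bromofuran-2-yl)acetaldehyde, via enol ether 13 (not isolated)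
Conditions: Ph3P(CH2OMe)Cl, KOt-Bu, THF, 0 °C; then 2 M HCl, THF, rt
Reagents that add atoms: (methoxymethyl)triphenylphosphonium chloride (COC[P+](c1ccccc1)(c1ccccc1)c1ccccc1.[Cl-]); water (O)
Why: Wittig methoxymethylenation and hydrolysis of the enol ether give the one-carbon homologue, which puts C13 between the furan and the aldehyde carbon C14; the labile aldehyde is used crude.

Step 11
Reactants: 14 2-(4-bromofuran-2-yl)acetaldehyde; 11 [(3Z)-hex-3-en-1-yl]triphenylphosphonium iodide
Product: 16 4-bromo-2-[(2Z,5Z)-octa-2,5-dien-1-yl]furan, via ylide 15 (not isolated)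
Conditions: 11, NaN(SiMe3)2, THF, −78 °C; then 14, −78 to 0 °C
Reagents that add atoms: none
Why: Salt-free Wittig reaction of a non-stabilized ylide with an aliphatic aldehyde sets C14=C15 as the Z-alkene under kinetic control; inverse addition at low temperature limits enolization of 14.

Step 12
Reactants: 16 4-bromo-2-[(2Z,5Z)-octa-2,5-dien-1-yl]furan; 8 methyl 5,6,7-trideoxy-2,3-O-isopropylidene-4-O-triisopropylsilyl-aldehydo-L-arabino-octuronate
Product: 18 methyl 8-[3-bromo-5-[(2Z,5Z)-octa-2,5-dien-1-yl]furan-2-yl]-8-hydroxy-6,7-(isopropylidenedioxy)-5-(triisopropylsilyloxy)octanoate (both C8 epimers), via lithiofuran 17 (not isolated)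
Conditions: LiN(i-Pr)2 (1.0 equiv), THF, −78 °C; then 8, −78 °C; NH4Cl
Reagents that add atoms: none
Why: Deprotonation of the bromofuran at the α-position next to bromine (the most acidic ring C–H) and 1,2-addition of the furyllithium to the aldehyde, which is much faster than attack on the ester; the C8 carbinol may form as a mixture because step 13 erases it.

Step 13
Reactants: 18 methyl 8-[3-bromo-5-[(2Z,5Z)-octa-2,5-dien-1-yl]furan-2-yl]-8-hydroxy-6,7-(isopropylidenedioxy)-5-(triisopropylsilyloxy)octanoate
Product: 19 methyl 7-[(1S,2S)-4-bromo-2-hydroxy-2-[(2Z,5Z)-octa-2,5-dien-1-yl]-5-oxocyclopent-3-en-1-yl]-6,7-(isopropylidenedioxy)-5-(triisopropylsilyloxy)heptanoate (8S,12S; the C8 epimer of the target series)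
Conditions: ZnCl2 (2 equiv), 1,4-dioxane–H2O (3:1), 85 °C, degassed
Reagents that add atoms: water (O)
Why: Piancatelli rearrangement: ZnCl2-assisted ionization of either C8 epimer of 18 gives the same furfuryl cation, water adds at the alkyl-bearing furan carbon (C12), the hemiketal opens to the 1,4-dihydroxypentadienyl cation C8=C9(OH)–C10(Br)=C11–C12(OH)+, and a thermal conrotatory 4π electrocyclization forms the C8–C12 bond and closes the ring C8–C12 (an electrocyclic closure, not a Baldwin-type attack). The closest known reaction is the ZnCl2-promoted rearrangement of 5-methyl-2-furylcarbinols to trans-4-hydroxy-4-methyl-5-substituted cyclopent-2-enones. At C12 the hydroxyl, as the stronger donor, should rotate outward and the octadienyl CH2 inward; the face on which C12 bonds is dictated by C7, whose hydrogen eclipses the C8=C9 enol bond (allylic 1,3-strain with O9–H), so that closure takes place anti to the C7–O bond of the dioxolane. The same face results if O7 is held in the plane by a hydrogen bond to O9–H and closure occurs anti to C6; both arguments lead to 12S. At C8 the side chain sits outward on the enol terminus, away from the C10 bromine, so conrotation places it trans to the C12 hydroxyl, which is 8S, the C8 epimer of the target; step 15 corrects it. The step needs capture of water at C12 in preference to other reactions of the cation: the trans-fused dioxolane keeps O5 from reaching C8 (a trans-fused bicyclo[3.3.0] oxonium ion would be required) and no free hydroxyl is near the cation. It also needs the torquoselectivity just described. The α-bromoenone emerges directly because the bromine sits on furan C3.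

Step 14
Reactants: 19 methyl 7-[(1S,2S)-4-bromo-2-hydroxy-2-[(2Z,5Z)-octa-2,5-dien-1-yl]-5-oxocyclopent-3-en-1-yl]-6,7-(isopropylidenedioxy)-5-(triisopropylsilyloxy)heptanoate
Product: 20 methyl 7-[(1S,2S)-4-bromo-2-hydroxy-2-[(2Z,5Z)-octa-2,5-dien-1-yl]-5-oxocyclopent-3-en-1-yl]-6,7-dihydroxy-5-(triisopropylsilyloxy)heptanoate (8S,12S)
Conditions: TFA–H2O (4:1), CH2Cl2, 0 °C
Reagents that add atoms: none
Why: Acid hydrolysis of the isopropylidene acetal; the triisopropylsilyl ether is stable to brief aqueous acid, the C12 carbinol does not ionize because its cation would be conjugated with the electron-poor enone, and any diol already formed in step 13 converges here.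

Step 15
Reactants: 20 methyl 7-[(1S,2S)-4-bromo-2-hydroxy-2-[(2Z,5Z)-octa-2,5-dien-1-yl]-5-oxocyclopent-3-en-1-yl]-6,7-dihydroxy-5-(triisopropylsilyloxy)heptanoate
Product: 21 methyl 7-[(1R,2S)-4-bromo-2-hydroxy-2-[(2Z,5Z)-octa-2,5-dien-1-yl]-5-oxocyclopent-3-en-1-yl]-6,7-dihydroxy-5-(triisopropylsilyloxy)heptanoate (8R,12S)
Conditions: DBU (0.2 equiv), CH2Cl2, 0 °C to rt; recovered 20 resubmitted
Reagents that add atoms: none
Why: Base-mediated epimerization through the C8 enolate, the cis-to-trans equilibration known for 2,3-disubstituted cyclopentanones: the isomer with the two carbon chains trans and the C7 and C12 hydroxyls on the same side should be favoured. An amidine in an aprotic solvent deprotonates the C–H acid but not the hydroxyls, which keeps retro-aldol cleavage and loss of hydroxide slow; C12 is quaternary and is not touched.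

Step 16
Reactants: 21 methyl 7-[(1R,2S)-4-bromo-2-hydroxy-2-[(2Z,5Z)-octa-2,5-dien-1-yl]-5-oxocyclopent-3-en-1-yl]-6,7-dihydroxy-5-(triisopropylsilyloxy)heptanoate
Product: 22 methyl (5S,6S,7S)-7-[(1R,2S)-4-bromo-2-hydroxy-2-[(2Z,5Z)-octa-2,5-dien-1-yl]-5-oxocyclopent-3-en-1-yl]-5,6,7-trihydroxyheptanoate
Conditions: HF·pyridine, pyridine, THF, 0 °C to rt
Reagents that add atoms: none
Why: Buffered fluoride cleavage of the silyl ether, the standard last step for β-hydroxy cyclopentenone prostanoids; the medium is neither acidic nor basic enough to lactonize the δ-hydroxy ester or to enolize C8.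

## Compound list

1 | L-arabinose (drawn as the open-chain aldehyde) | O=C[C@H](O)[C@@H](O)[C@@H](O)CO | starting material
2 | L-arabinose diethyl dithioacetal | CCSC(SCC)[C@H](O)[C@@H](O)[C@@H](O)CO | intermediate
3 | 2,3:4,5-di-O-isopropylidene-L-arabinose diethyl dithioacetal | CCSC(SCC)[C@@H]1OC(C)(C)O[C@H]1[C@@H]2COC(C)(C)O2 | intermediate
4 | 2,3-O-isopropylidene-L-arabinose diethyl dithioacetal | CCSC(SCC)[C@@H]1OC(C)(C)O[C@H]1[C@@H](O)CO | intermediate
5 | 5-deoxy-5-iodo-2,3-O-isopropylidene-L-arabinose diethyl dithioacetal | CCSC(SCC)[C@@H]1OC(C)(C)O[C@H]1[C@@H](O)CI | intermediate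
6 | 5-deoxy-5-iodo-2,3-O-isopropylidene-4-O-triisopropylsilyl-L-arabinose diethyl dithioacetal | CCSC(SCC)[C@@H]1OC(C)(C)O[C@H]1[C@@H](O[Si](C(C)C)(C(C)C)C(C)C)CI | intermediate
7 | methyl 5,6,7-trideoxy-2,3-O-isopropylidene-4-O-triisopropylsilyl-L-arabino-octuronate diethyl dithioacetal | CCSC(SCC)[C@@H]1OC(C)(C)O[C@H]1[C@@H](O[Si](C(C)C)(C(C)C)C(C)C)CCCC(=O)OC | intermediate
8 | methyl 5,6,7-trideoxy-2,3-O-isopropylidene-4-O-triisopropylsilyl-aldehydo-L-arabino-octuronate (sugar C1 = C8 of the target) | O=C[C@@H]1OC(C)(C)O[C@H]1[C@@H](O[Si](C(C)C)(C(C)C)C(C)C)CCCC(=O)OC | intermediate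
9 | (Z)-hex-3-en-1-ol | CC/C=C\CCO | starting material
10 | (Z)-1-iodohex-3-ene | CC/C=C\CCI | intermediate
11 | [(3Z)-hex-3-en-1-yl]triphenylphosphonium iodide | CC/C=C\CC[P+](c1ccccc1)(c1ccccc1)c1ccccc1.[I-] | intermediate
12 | 4-bromofuran-2-carbaldehyde | O=Cc1cc(Br)co1 | starting material
13 | 4-bromo-2-(2-methoxyethenyl)furan (E/Z mixture) | COC=Cc1cc(Br)co1 | intermediate
14 | 2-(4-bromofuran-2-yl)acetaldehyde | O=CCc1cc(Br)co1 | intermediate
15 | [(3Z)-hex-3-en-1-ylidene]triphenylphosphorane | CC/C=C\CC=P(c1ccccc1)(c1ccccc1)c1ccccc1 | intermediate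
16 | 4-bromo-2-[(2Z,5Z)-octa-2,5-dien-1-yl]furan | CC/C=C\C/C=C\Cc1cc(Br)co1 | intermediate
17 | 3-bromo-2-lithio-5-[(2Z,5Z)-octa-2,5-dien-1-yl]furan | CC/C=C\C/C=C\Cc1cc(Br)c([Li])o1 | intermediate
18 | methyl 8-[3-bromo-5-[(2Z,5Z)-octa-2,5-dien-1-yl]furan-2-yl]-8-hydroxy-6,7-(isopropylidenedioxy)-5-(triisopropylsilyloxy)octanoate (C5–C7 as in 8; both C8 epimers) | CC/C=C\C/C=C\Cc1cc(Br)c(o1)C(O)[C@@H]2OC(C)(C)O[C@H]2[C@@H](O[Si](C(C)C)(C(C)C)C(C)C)CCCC(=O)OC | intermediate
19 | methyl 7-[(1S,2S)-4-bromo-2-hydroxy-2-[(2Z,5Z)-octa-2,5-dien-1-yl]-5-oxocyclopent-3-en-1-yl]-6,7-(isopropylidenedioxy)-5-(triisopropylsilyloxy)heptanoate (C5–C7 as in 8; 8S,12S) | CC/C=C\C/C=C\C[C@@]1(O)C=C(Br)C(=O)[C@H]1[C@@H]2OC(C)(C)O[C@H]2[C@@H](O[Si](C(C)C)(C(C)C)C(C)C)CCCC(=O)OC | intermediate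
20 | methyl 7-[(1S,2S)-4-bromo-2-hydroxy-2-[(2Z,5Z)-octa-2,5-dien-1-yl]-5-oxocyclopent-3-en-1-yl]-6,7-dihydroxy-5-(triisopropylsilyloxy)heptanoate (C5–C7 as in 8; 8S,12S) | CC/C=C\C/C=C\C[C@@]1(O)C=C(Br)C(=O)[C@H]1[C@H](O)[C@@H](O)[C@@H](O[Si](C(C)C)(C(C)C)C(C)C)CCCC(=O)OC | intermediate
21 | methyl 7-[(1R,2S)-4-bromo-2-hydroxy-2-[(2Z,5Z)-octa-2,5-dien-1-yl]-5-oxocyclopent-3-en-1-yl]-6,7-dihydroxy-5-(triisopropylsilyloxy)heptanoate (C5–C7 as in 8; 8R,12S) | CC/C=C\C/C=C\C[C@@]1(O)C=C(Br)C(=O)[C@@H]1[C@H](O)[C@@H](O)[C@@H](O[Si](C(C)C)(C(C)C)C(C)C)CCCC(=O)OC | intermediate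
22 | methyl (5S,6S,7S)-7-[(1R,2S)-4-bromo-2-hydroxy-2-[(2Z,5Z)-octa-2,5-dien-1-yl]-5-oxocyclopent-3-en-1-yl]-5,6,7-trihydroxyheptanoate | CC/C=C\C/C=C\C[C@@]1(O)C=C(Br)C(=O)[C@@H]1[C@H](O)[C@@H](O)[C@@H](O)CCCC(=O)OC | target

## Step count and least certain steps

Total step count: 16. Longest linear sequence: 12 steps (steps 1–7 and 12–16).

Step 13 (key step). Most likely to go wrong:
- Poor or reversed facial selectivity of the electrocyclization, which would lead into the 12-epimeric series that step 15 cannot repair.
- Loss of the furfuryl cation by proton loss toward C13 (the allylic CH2 gives a conjugated triene) or by hydride shift from C7.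
- Slow water addition at the substituted furan carbon, so that the β-alkoxy ketone product is exposed to hot Lewis acid for too long and eliminates across C7–C8.

Step 15. Most likely to go wrong: the C8 enolate eliminates the C7 or C12 oxygen instead of being reprotonated, the ring opens by retro-aldol cleavage (which would also scramble C12), or the equilibrium is less one-sided than expected. Fallback: it sets out from 20 and comes back at 22. All three hydroxyls of 20 are capped with N-(trimethylsilyl)imidazole to give the tris(trimethylsilyl) ether F1, in which no alkoxide can form and retro-aldol cleavage is blocked. F1 is equilibrated with DBU to its C8 epimer F2, and HF·pyridine then removes all four silyl groups to give 22.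

Step 12. Most likely to go wrong: the amide base or the furyllithium removes a proton from the doubly activated CH2 groups of 16 (C13, C16) or from the α-carbon of aldehyde 8, which would isomerize the diene, epimerize C7 or open the acetonide by β-elimination. Fallback: it sets out from 16 and comes back at 18. The lithiofuran 17 is quenched with iodine to the iodofuran F3, which is stable and can be purified. F3 is coupled with 8 under Nozaki–Hiyama–Kishi conditions (CrCl2, catalytic NiCl2, DMF), a non-basic addition that inserts into the C–I bond in preference to the C–Br bond and gives 18.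

Step 6. Most likely to go wrong: the C5 radical abstracts the dithioacetal hydrogen by 1,5-transfer or is reduced before it adds to the acrylate, and the iodide 6 is alkylated intramolecularly by a dithioacetal sulfur on heating. Fallback: it sets out from 4 and comes back at 7, with an ionic C–C bond formation in place of the radical one. Diol 4 is closed to the terminal epoxide F4 (PPh3, diisopropyl azodicarboxylate). F4 is opened at the primary carbon by lithiated methyl propiolate with BF3·OEt2 at −78 °C to the hydroxy ynoate F5, which is silylated (TIPSOTf, 2,6-lutidine) to F6. The triple bond of F6 is saturated with diimide (TsNHNH2, NaOAc), which tolerates sulfur, to give 7.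

## Further compounds

F1 | step 15 | 6,7,12-tris-O-trimethylsilyl derivative of 20 | CC/C=C\C/C=C\C[C@@]1(O[Si](C)(C)C)C=C(Br)C(=O)[C@H]1[C@H](O[Si](C)(C)C)[C@@H](O[Si](C)(C)C)[C@@H](O[Si](C(C)C)(C(C)C)C(C)C)CCCC(=O)OC
F2 | step 15 | 6,7,12-tris-O-trimethylsilyl derivative of 21 | CC/C=C\C/C=C\C[C@@]1(O[Si](C)(C)C)C=C(Br)C(=O)[C@@H]1[C@H](O[Si](C)(C)C)[C@@H](O[Si](C)(C)C)[C@@H](O[Si](C(C)C)(C(C)C)C(C)C)CCCC(=O)OC
F3 | step 12 | 3-bromo-2-iodo-5-[(2Z,5Z)-octa-2,5-dien-1-yl]furan | CC/C=C\C/C=C\Cc1cc(Br)c(I)o1
F4 | step 6 | 4,5-anhydro-2,3-O-isopropylidene-L-arabinose diethyl dithioacetal | CCSC(SCC)[C@@H]1OC(C)(C)O[C@H]1[C@@H]2CO2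
F5 | step 6 | 5-deoxy-2,3-O-isopropylidene-5-C-(3-methoxy-3-oxoprop-1-yn-1-yl)-L-arabinose diethyl dithioacetal | CCSC(SCC)[C@@H]1OC(C)(C)O[C@H]1[C@@H](O)CC#CC(=O)OC
F6 | step 6 | 4-O-triisopropylsilyl ether of F5 | CCSC(SCC)[C@@H]1OC(C)(C)O[C@H]1[C@@H](O[Si](C(C)C)(C(C)C)C(C)C)CC#CC(=O)OC
A1 | alternative 1 | (S)-2-bromo-4-hydroxy-4-[(2Z,5Z)-octa-2,5-dien-1-yl]cyclopent-2-en-1-one | CC/C=C\C/C=C\C[C@@]1(O)C=C(Br)C(=O)C1
A2 | alternative 1 | methyl (5S,6S)-5,6-bis(tert-butyldimethylsilyloxy)-7-oxoheptanoate | O=C[C@@H](O[Si](C)(C)C(C)(C)C)[C@@H](O[Si](C)(C)C(C)(C)C)CCCC(=O)OC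
A3 | alternative 2 | trans-3-bromo-4-hydroxycyclopent-2-en-1-one carrying at C5 the protected C1–C7 chain of 8 (C12 ketone, C9 carbinol, C8 as in the target) | O=C1C=C(Br)[C@@H](O)[C@@H]1[C@@H]2OC(C)(C)O[C@H]2[C@@H](O[Si](C(C)C)(C(C)C)C(C)C)CCCC(=O)OC
A4 | alternative 2 | (2Z,5Z)-1-chloroocta-2,5-diene | CC/C=C\C/C=C\CCl
A5 | alternative 3 | methyl (10E,14Z,17Z)-10-bromo-6,7-(isopropylidenedioxy)-9,12-dioxo-5-(triisopropylsilyloxy)icosa-10,14,17-trienoate (C5–C7 as in 8) | CC/C=C\C/C=C\CC(=O)/C=C(Br)\C(=O)C[C@@H]1OC(C)(C)O[C@H]1[C@@H](O[Si](C(C)C)(C(C)C)C(C)C)CCCC(=O)OC
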